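**Late readings.** Start at the end of the runs. At 25.0 min green still holds 30.1 % of intermediate, barely below its 30.6 % at 15.0 min, while teal, with more coupling partner, is down to 0.6 %. So I ask you to read the coupling partner as the concentration that sets the order of the rate: I take the intermediate to fall in proportion to it.

| flask | starting material | coupling partner | protic impurity | catalyst | remark | time |
|---|---|---|---|---|---|---|
| grey | 0.052 M | 0.052 M | 0.026 M | 1.2 mM | run made earlier |  |
| green | 0.052 M | 0.035 M | 0.026 M | 1.2 mM | run made earlier |  |
| teal | 0.052 M | 0.078 M | 0.026 M | 1.2 mM | run made earlier |  |
| red | 0.052 M | 0.052 M | 0.039 M | 1.2 mM | run made earlier |  |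
| noon | 0.052 M | 0.0520 M (fed, over 30.0 min) | 0.0260 M | 1.2 mM | a stirred flask in which coupling partner is dosed at a steady rate over 30.0 min without added volume, worked up at 30 min | 30 min |
| summer | 0.052 M (fed, over 30.0 min) | 0.0520 M | 0.0260 M | 1.2 mM | a stirred flask in which starting material is dosed at a steady rate over 30.0 min without added volume, worked up at 30 min | 30 min |
| spring | 0.052 M | 0.0520 M | 0.0260 M | 1.2 mM | everything together in a closed stirred flask, run for 30 min | 30 min |
| midnight | 0.052 M | 0.0520 M | 0.0260 M | 1.2 mM | a single well-mixed tank run continuously and read at steady state, 30 min in it on average |  |

| run | time / min | intermediate / % | product / % |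
|---|---|---|---|
| grey | 2.50 | 32.7 | 24.5 |
| grey | 6.00 | 21.6 | 39.2 |
| grey | 12.0 | 14.7 | 47.2 |
| grey | 30.0 | 10.3 | 51.0 |
| green | 3.00 | 39.2 | 19.7 |
| green | 8.00 | 32.2 | 29.1 |
| green | 15.0 | 30.6 | 31.9 |
| green | 25.0 | 30.1 | 31.7 |
| teal | 2.00 | 26.3 | 28.7 |
| teal | 4.00 | 15.2 | 44.2 |
| teal | 10.0 | 3.7 | 58.2 |
| teal | 25.0 | 0.6 | 61.6 |
| red | 3.00 | 33.4 | 24.2 |
| red | 8.00 | 26.7 | 35.1 |
| red | 15.0 | 23.5 | 37.9 |
| red | 25.0 | 23.3 | 38.7 |

(readings scatter by 0.3 percentage points)

- the stated concentrations are those of everything mixed, before any reaction; amounts are the same in each set-up
- the feed brings no volume worth counting
- the earlier runs were made in a closed, stirred flask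

- the set-up with the highest amount of intermediate at the outlet or at the end, in percent of the starting material put in ("none" if the first two lie within 2 percentage points) (noon / summer / spring / midnight / none)
- amount of intermediate at the outlet or at the end, in percent of the starting material put in, noon
- amount of intermediate at the outlet or at the end, in percent of the starting material put in, summer
- amount of intermediate at the outlet or at the end, in percent of the starting material put in, spring
- amount of intermediate at the outlet or at the end, in percent of the starting material put in, midnight

**The ladder.** On the fastest rung the intermediate forms: in grey, intermediate plus product stand at 60.8 % by 6.00 min and 61.3 % at the last reading, and the rest shows in neither reading. On the next rung, intermediate and protic impurity share the partner. I take both rates as first order in partner, so partner cancels from their ratio. On the last rung, in green, the readings level off.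

**The split.** Suppose green has no partner left at its last reading. Its partner balance then leaves 28.8 % of the impurity, and its intermediate stands at 48.7 % of intermediate plus product. That gives 1.73. This logarithm of the impurity fraction left, over the logarithm of the intermediate fraction left, is my selectivity factor. Red, read the same way, gives 1.74.

**My reckoning.** Spring is grey's recipe, so I expect 10.3 %. At grey's last reading, intermediate is 16.8 % of intermediate plus product: with this factor that end state costs 0.0513 M of partner, close to the 0.052 M grey was charged. Noon has the same charge, and I took partner to cancel from the factor, so I start noon from that same end state. I expect the last of the feed to be still unreacted at work-up, so I put noon somewhat above spring. In summer, with the starting material fed over 30.0 min, I let the impurity take its whole charge's worth of partner, which puts product near 50.0 %.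

**The forecast.** It names summer, with 23 % for noon, 46 % for summer, 10.3 % for spring and 39 % for midnight, noon being where “coupling partner is rationed”.

**The flasks.** Noon gives 16.9 %, summer 44.0 %, spring 10.0 % and midnight 35.5 %, so summer leads.

    starting material + catalyst → catalyst + intermediate (k = 12.9 /M/s)
    coupling partner + catalyst + intermediate → catalyst + product (k = 149 /M²/s)
    2 starting material → homo dimer (k = 0.221 /M/s)
    coupling partner + protic impurity → quenched reagent (k = 0.232 /M/s)

**Neighbour flask.** Noon ends with 19 % of its impurity, and 16.9 % of intermediate beside 44.4 % of product, so the same ratio there is 1.31, lower than green's 1.73. Now take noon with 0.10 M of protic impurity, which keeps 60 % of it. Green's factor gives 45.6 % of intermediate, and noon's own factor gives 41.5 %. That flask ends with 41.5 % of intermediate.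

The earlier runs and the new flask stem from a simulated flask for substances that don't exist, noise included.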